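How much target can you take from this flask, at what moment, and for how long?

| setting | Saturday's | Friday's | flask |
|---|---|---|---|
| substrate | 0.066 M | 0.066 M | 0.066 M |
| reagent | 0.67 equiv | 1.5 equiv | 1.00 equiv |
| remark | run made earlier | run made earlier |  |
| time |  |  | 1.5 h |

| run | time / min | target / % | substrate / % |
|---|---|---|---|
| Saturday's | 1.50 | 4.3 | 93.9 |
| Saturday's | 3.00 | 7.9 | 91.6 |
| Saturday's | 6.00 | 9.7 | 85.3 |
| Saturday's | 10.0 | 9.5 | 82.7 |
| Saturday's | 20.0 | 7.7 | 80.3 |
| Saturday's | 40.0 | 5.5 | 77.3 |
| Saturday's | 80.0 | 4.4 | 75.6 |
| Friday's | 1.50 | 10.0 | 87.3 |
| Friday's | 3.00 | 15.3 | 80.1 |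
| Friday's | 6.00 | 16.0 | 73.3 |
| Friday's | 10.0 | 15.8 | 69.9 |
| Friday's | 20.0 | 11.3 | 66.3 |
| Friday's | 40.0 | 8.5 | 64.6 |
| Friday's | 80.0 | 4.7 | 65.3 |

(readings scatter by 0.5 percentage points)

- the moment within 1.5 h at which there is most target
- the amount of target, in percent of the substrate charged, at that time
- earliest time at which at least nineteen twentieths of that best amount are there
- latest time at which they still are



1. In both earlier runs target rises and then falls, so it is an intermediate. In both, the highest reading stands at 6.00 min and the next highest at 10.0 min. I expect this flask's peak near those times, so what I reckon here is its height.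

2. Friday's run has 2.24 times the reagent of Saturday's run. At the first reading its target is 2.33 times Saturday's, close to that ratio. At the peak reading it is 1.65 times, which is less.

3. So I solve each end and join them. For a small charge e, in equivalents, I let the peak grow in proportion to e, and for a large charge I let it bend towards a ceiling C, a fraction of the substrate charged. The join is: peak = C·e/(e + h). The peak readings of the two runs give C = 33.6 % and h = 1.65, the half-charge: the charge at which the peak stands at half of C. These two constants come from two scattered readings, so the rule is still untested.

4. For this flask, at 1.00 equiv, my rule gives a peak of 12.7 %.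

5. The forecast says 12.7 % at 0.117 h, with the window from 0.062 h to 0.185 h. It reads the runs this way: “Target peaks early, then decays steadily even after substrate stops being consumed”.

The flask gives 12.7 % at 0.111 h, and the window runs from 0.0724 h to 0.172 h, opening later than the forecast said. At the best time it still holds 80.0 % of its substrate and 63.4 % of its reagent. That best is 37.8 % of C, and e/(e + h) at this charge gave 37.7 %.

    target ⇌ isomer of the product B (K = 1.40, k = 0.00110 /s)
    2 reagent → self-condensation product (k = 0.00520 /M/s)
    substrate + reagent → isomer of the product A (k = 0.00200 /M/s)
    substrate + reagent ⇌ target (K = 4.70 /M, k = 0.0170 /M/s)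

Now take the neighbour charged with 0.250 equiv, less reagent than Saturday's run. With the same C and h the rule gives 4.42 %. The computed best there is 3.96 %, which is 0.46 percentage points lower.

Readings and results stem from a simulated flask with constants of no real substance.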